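**Retrosynthetic overview**
1. Endgame: removing the C3 isovalerate, the C11=C13 methylene, the trans-1,10-oxirane (C10–O displaces C1–OTs with inversion) and the C8 epoxyangelate (acid 21, from an asymmetric epoxidation) leads back to hydroxy lactone 17.
2. 17 comes from the 2-alkylcyclodec-4-ene-1,3-dione 14 by a hydroxyl-relayed reduction (C10–OH→C8, then C8–OH→C6, both 1,3-anti). The labile C7 is funnelled to one configuration, and the γ-lactone then closes.
3. Enabling feature: in the ten-membered carbocycle C1–C10 the oxygens on C6 and C8 flank C7, which is a masked cyclic 1,3-diketone. That diketone is the retro-aldol product of a 1-siloxybicyclo[6.2.0]decan-9-one: cutting the fusion bond C6–C9 merges the eight-membered ring (C1–C6, C9, C10) and the cyclobutanone (C6–C7–C8–C9) into the ten-membered ring.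
4. The cyclobutanone arises from dichloroketene and the silyl dienol ether of cyclooctenone 8. The eight-membered ring, both methyl groups (on C4 and C10) and the Z-C4=C5 alkene are bought as isoprene dimer 1. C3 is set by CBS reduction and C1/C10 by syn-dihydroxylation.
5. Ring order: eight-membered ring (purchased) → cyclobutanone → ten-membered ring → γ-lactone → oxirane.

Key step: step 10

Remark on locants: germacrane numbering is used. The ring is C1–C10, C14 is the methyl on C10, C15 the methyl on C4, and C11/C12/C13 are the lactone α-carbon, carbonyl and methylene. Primes denote the epoxyangelate.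
Assumption: technical 1, which contains the 1,6-dimethyl isomer, is treated as the pure 1,5-isomer after enrichment by fractional distillation.

Step 1
Reactants: 1 (1Z,5Z)-1,5-dimethylcycloocta-1,5-diene
Product: 3 (2Z,6Z)-2,6-dimethylcycloocta-2,6-dien-1-one, via racemic dienol 2 (not isolated)
Conditions: SeO2 (20 mol %), t-BuOOH, CH2Cl2, 0 °C to rt, partial conversion; crude product then DMP, CH2Cl2, 0 °C
Reagents that add atoms: tert-butyl hydroperoxide CC(C)(C)OO
Why: The SeO2/TBHP allylic hydroxylation (ene reaction, then [2,3]-shift) oxidises the ring CH2 attached to the methyl-bearing alkene carbon (future C3), as is usual for 1-methylcycloalkenes, and Dess–Martin oxidation of the crude alcohol/enone mixture converges on the achiral dienone, so no stereocentre has to be controlled.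

Step 2
Reactants: 3 (2Z,6Z)-2,6-dimethylcycloocta-2,6-dien-1-one
Product: 4 (1S,2Z,6Z)-2,6-dimethylcycloocta-2,6-dien-1-ol (carbinol carbon = C3)
Conditions: (R)-Me-CBS (20 mol %), catecholborane, toluene, −78 °C; aqueous work-up
Reagents that add atoms: none
Why: In this Corey–Bakshi–Shibata reduction the α-methylalkenyl flank (C4) acts as the large group and the C2 methylene as the small group, so the (R)-catalyst should give the (S)-carbinol at C3, and catecholborane at low temperature avoids hydroboration of the two trisubstituted alkenes.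

Step 3
Reactants: 4 (1S,2Z,6Z)-2,6-dimethylcycloocta-2,6-dien-1-ol
Product: 5 tert-butyldimethylsilyl ether of 4
Conditions: TBSCl, imidazole, DMF, rt
Reagents that add atoms: tert-butyldimethylsilyl chloride CC(C)(C)[Si](C)(C)Cl
Why: Standard silylation masks the C3 alcohol, because a free Z-γ-hydroxy enone (once C6 is a ketone) would cyclise to a hemiketal and dehydrate to a furan.

Step 4
Reactants: 5 tert-butyldimethylsilyl ether of 4
Product: 6 (1R,2S,4S,5Z)-4-(tert-butyldimethylsilyloxy)-1,5-dimethylcyclooct-5-ene-1,2-diol (C10 R; C1 S; C3 S; the two OH groups cis to each other and trans to OTBS)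
Conditions: OsO4 (2 mol %), NMO, acetone/H2O, 0 °C
Reagents that add atoms: N-methylmorpholine N-oxide C[N+]1([O-])CCOCC1; water O
Why: In this Upjohn dihydroxylation the remote electron-rich C1=C10 alkene should react before C4=C5, which is deactivated and shielded by the allylic OTBS group, and suprafacial addition on the ring face opposite to that bulky group sets C1 and C10 relative to C3.

Step 5
Reactants: 6 diol
Product: 7 C1 mono-p-toluenesulfonate of 6 (C10–OH free)
Conditions: TsCl, Et3N, Me3N·HCl (cat.), CH2Cl2, 0 °C
Reagents that add atoms: p-toluenesulfonyl chloride Cc1ccc(cc1)S(=O)(=O)Cl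
Why: Sulfonylation selects the secondary C1–OH over the tertiary C10–OH, and the cis-hydroxy tosylate can be carried forward because the O–C10–C1–O torsion equals the ring torsion C9–C10–C1–C2, so the antiperiplanar geometry needed for oxirane closure is out of reach in an eight-membered ring.

Step 6
Reactants: 7 hydroxy tosylate
Product: 8 (2Z,4S,6S,7R)-4-(tert-butyldimethylsilyloxy)-7-hydroxy-3,7-dimethyl-6-(tosyloxy)cyclooct-2-en-1-one (ketone = C6)
Conditions: Rh2(cap)4 (1 mol %), 70 % aq. t-BuOOH, 1,2-dichloroethane, 40 °C, no base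
Reagents that add atoms: tert-butyl hydroperoxide CC(C)(C)OO
Why: In this dirhodium-caprolactamate/TBHP allylic oxidation (peroxyl-radical chain) hydrogen abstraction at the unhindered C6H2 and oxygenation at the less substituted allyl terminus give the β-methyl enone, as with 1-methylcycloalkenes, and the base-free medium spares the β-hydroxy/γ-tosyloxy ketone.

Step 7
Reactants: 8 cyclooctenone
Product: 9 bis(trimethylsilyl) derivative of 8 (cross-conjugated siloxydiene C4=C5–C6(OTMS)=C9; C10–OTMS)
Conditions: TMSCl (excess) present from the start, LDA (2.4 equiv), THF, −78 °C; Et3N, pentane work-up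
Reagents that add atoms: chlorotrimethylsilane C[Si](C)(C)Cl
Why: Kinetic α′-deprotonation of the enone toward C9 (the behaviour of isophorone) with in situ silyl trapping gives the 2-siloxydiene and silylates C10–O in the same operation, and immediate capture at −78 °C forestalls retro-aldol cleavage, β-elimination and 1,3-displacement of the tosylate.

Step 8
Reactants: 9 siloxydiene
Product: 10 cis-fused 10,10-dichloro-1-(trimethylsilyloxy)bicyclo[6.2.0]dec-2-en-9-one bearing 3-Me/4-OTBS/6-OTs/7-Me/7-OTMS (bicyclo C1 = C6; C8 = C9; C9 = C8; C10 = C7; drawn with the cyclobutanone on the face of the C14 methyl)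
Conditions: Cl2CHCOCl, Et3N (slow addition), hexanes, 0 °C to rt
Reagents that add atoms: dichloroacetyl chloride O=C(Cl)C(Cl)Cl
Why: In this ketene/enol ether [2+2] cycloaddition the nucleophilic C9 attacks the ketene carbonyl carbon (future C8) and the CCl2 terminus (future C7) closes on the siloxy-bearing C6, so the regiochemistry is fixed by the enol-ether polarisation, cis-fusion is obligatory, and the facial ratio does not matter because the stereocentres at C6 and C9 are erased in step 10.

Step 9
Reactants: 10 dichlorocyclobutanone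
Product: 11 1-(trimethylsilyloxy)bicyclo[6.2.0]dec-2-en-9-one (10 with CH2 in place of CCl2)
Conditions: Zn dust, AcOH/TMEDA, EtOH, 0 °C to rt
Reagents that add atoms: none
Why: This buffered zinc reduction of the α,α-dichloroketone is the standard follow-up to dichloroketene cycloadditions, and removing the chlorines first prevents a later cleavage toward a chlorine-stabilised C7 carbanion.

Step 10
Reactants: 11 siloxybicyclo[6.2.0]decenone
Product: 14 methyl 2-[(4Z,6S,8S,9R)-6-(tert-butyldimethylsilyloxy)-9-hydroxy-5,9-dimethyl-1,3-dioxo-8-(tosyloxy)cyclodec-4-en-2-yl]acetate (C7 labile), via cyclobutanolate 12 (not isolated), via ten-membered diketonate 13 (not isolated)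
Conditions: TBAF (2.05 equiv)/AcOH (1.0 equiv), THF, −78 to −20 °C; then ICH2CO2Me, 0 °C
Reagents that add atoms: methyl iodoacetate COC(=O)CI
Why: Fluoride strips both TMS groups, and the tertiary cyclobutanolate at C6, which is the aldolate of the C8 ketone, fragments by retro-aldol cleavage of the ring-fusion bond C6–C9; release of cyclobutane strain (about 26 kcal/mol) merges the eight- and four-membered rings into the ten-membered ring, a proton shift from C7 gives the tetrabutylammonium 1,3-diketonate, and this is C-alkylated by methyl iodoacetate to form the C7–C11 bond. The closest known reaction type is the two-carbon ring expansion of dichloroketene/silyl enol ether adducts (1-siloxybicyclo[n.2.0]alkanones) to cycloalkane-1,3-diones, combined with the fluoride-mediated C-alkylation of β-diketones. No ring is closed by bond formation: the ten-membered ring arises by scission of the zero-atom bridge of the bicyclo[6.2.0] system, so no medium-ring cyclisation has to be paid for. No permanent stereocentre is created, because C6 becomes trigonal and C9 a methylene, so every diastereomer of 11 converges on one product; C7 stays labile until step 11, C1, C3 and C10 are untouched, and the Z geometry of C4=C5 enforced by the eight-membered ring is carried over. The step needs cleavage of C6–C9 rather than C6–C7, which is secured because the aldol/retro-aldol manifold is reversible and drains into the more acidic diketonate with an unsubstituted central carbon (C7), the alternative 2-acetylcyclooctenone having a tertiary central carbon wedged against the quaternary C10, and because the chlorines that would stabilise a C7 carbanion were removed in step 9. It also needs C- over O-alkylation (soft iodide, ammonium enolate) and survival of the C10–OH/C1–OTs pair, for which one equivalent of acetic acid keeps C10–OH protonated so that no oxirane, and hence no base-labile β,γ-epoxy ketone, forms while C8 is still a ketone.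

Step 11
Reactants: 14 alkylated cyclodecenedione
Product: 17 (1S,3S,6R,7R,8R,10R)-3-(tert-butyldimethylsilyloxy)-8,10-dihydroxy-1-(tosyloxy)germacr-4Z-en-6,12-olide (trans-fused lactone; C11 still CH2), via C8-hydroxy enone 15 (not isolated), via anti-diol ester 16 (not isolated)
Conditions: Me4NBH(OAc)3 (excess), MeCN/AcOH 1:1, −30 to 0 °C; aq. Rochelle salt; then PPTS (cat.), CH2Cl2, rt
Reagents that add atoms: none
Why: In this Saksena–Evans reduction run as a relay, the tertiary C10–OH binds the borohydride and delivers hydride to C8 through a chair transition state (1,3-anti), the rapidly epimerising C7 reacts through the Felkin–Anh rotamer with the C6 acyl group anti to the hydride (C11/O8 anti), the new C8–OH repeats the delivery onto the enone carbonyl C6 (1,2-mode, 1,3-anti), and acid-catalysed equilibrating 5-exo-trig lactonisation should settle on the trans-fused 6,12-olide, the arrangement that persists in 8β-hydroxy-germacran-6,12-olides.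

Step 12
Reactants: 18 methyl angelate, methyl (Z)-2-methylbut-2-enoate
Product: 19 (Z)-2-methylbut-2-en-1-ol
Conditions: DIBAL-H (2.2 equiv), CH2Cl2, −78 to 0 °C; aq. Rochelle salt
Reagents that add atoms: none
Why: DIBAL-H reduces the unsaturated ester in 1,2-fashion without touching the Z alkene geometry.

Step 13
Reactants: 19 (Z)-2-methylbut-2-en-1-ol
Product: 20 [(2R,3S)-2,3-dimethyloxiran-2-yl]methanol
Conditions: Ti(OiPr)4 (10 mol %), D-(−)-diethyl tartrate (12 mol %), t-BuOOH, 4 Å MS, CH2Cl2, −20 °C
Reagents that add atoms: tert-butyl hydroperoxide CC(C)(C)OO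
Why: In this Katsuki–Sharpless asymmetric epoxidation the D-(−)-tartrate catalyst gives the 2R epoxy alcohol (the L-(+) series gives 2S), and suprafacial oxygen transfer keeps the C3′ methyl cis to the CH2OH group, so both side-chain stereocentres are set together.

Step 14
Reactants: 20 epoxy alcohol
Product: 21 (2S,3S)-2,3-dimethyloxirane-2-carboxylic acid
Conditions: RuCl3·xH2O (2 mol %), NaIO4, MeCN/EtOAc/H2O, 0 °C to rt
Reagents that add atoms: sodium periodate [Na+].[O-]I(=O)(=O)=O; water O
Why: Catalytic RuO4 oxidation takes the epoxy alcohol to the epoxy acid without touching either stereocentre, and the C2′ descriptor changes to S only through the CIP priorities.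

Step 15
Reactants: 17 hydroxy lactone; 21 (2S,3S)-2,3-dimethyloxirane-2-carboxylic acid
Product: 23 8-O-[(2S,3S)-2,3-dimethyloxirane-2-carbonyl] derivative of 17, via mixed anhydride 22 (not isolated)
Conditions: 21, 2,4,6-trichlorobenzoyl chloride, Et3N, toluene, rt; then 17, DMAP, toluene, 40 °C
Reagents that add atoms: none
Why: Yamaguchi esterification couples the α-quaternary acid to the only secondary alcohol (C8–OH) with retention at C8, the tertiary C10–OH being inert.

Step 16
Reactants: 23 C8 ester
Product: 24 (1R,10R)-1,10-epoxide of the series (3-OTBS; 8-epoxyangelate; C11 still CH2)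
Conditions: NaH (1.3 equiv), THF, 0 °C to rt
Reagents that add atoms: none
Why: In this intramolecular Williamson closure (3-exo-tet) the C10 alkoxide displaces the C1 tosylate with inversion, turning the cis-diol array from the Z alkene into the trans-oxirane, because the ten-membered ring, unlike the eight-membered one, can adopt the near-antiperiplanar C9–C10–C1–C2 torsion, and because C8 is no longer a ketone the epoxide is not prone to base-induced isomerisation.

Step 17
Reactants: 24 epoxy lactone
Product: 27 α-methylene lactone (3-OTBS precursor of the target), via Mannich base 25 (not isolated), via methiodide 26 (not isolated)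
Conditions: LDA (1.3 equiv), THF, −78 °C; CH2=NMe2+ I−, −78 °C to rt; MeI, THF, rt; DBU, CH2Cl2, 0 °C
Reagents that add atoms: Eschenmoser's salt C[N+](C)=C.[I-]
Why: In this Eschenmoser methylenation (Mannich reaction of the lactone enolate, quaternisation, then β-elimination) the lactone CH2 is the only enolisable position, since the epoxyangelate has no α-hydrogen and the isovalerate is not yet present.

Step 18
Reactants: 27 silyl ether
Product: 28 3-hydroxy compound (desisovaleryl target)
Conditions: TBAF/AcOH (1:1), THF, 0 °C to rt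
Reagents that add atoms: none
Why: Acetic-acid-buffered fluoride desilylation frees the C3 alcohol without acid that could trigger transannular opening of the 1,10-epoxide and without enough basicity to add to the methylene lactone.

Step 19
Reactants: 28 3-hydroxy compound
Product: 29 target CNP0167461.1
Conditions: isovaleric anhydride, DMAP (cat.), pyridine, CH2Cl2, 0 °C to rt
Reagents that add atoms: isovaleric anhydride CC(C)CC(=O)OC(=O)CC(C)C
Why: DMAP-catalysed acylation of the single remaining alcohol proceeds with retention at C3 under conditions tolerated by both oxiranes and the methylene lactone.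

**Compound list**
1 | (1Z,5Z)-1,5-dimethylcycloocta-1,5-diene | C1/C=C(/C)CC/C=C(/C)C1 | starting material
2 | racemic (2Z,6Z)-2,6-dimethylcycloocta-2,6-dien-1-ol | C1/C=C(/C)C(O)C/C=C(/C)C1 | intermediate
3 | (2Z,6Z)-2,6-dimethylcycloocta-2,6-dien-1-one | C1/C=C(/C)C(=O)C/C=C(/C)C1 | intermediate
4 | (1S,2Z,6Z)-2,6-dimethylcycloocta-2,6-dien-1-ol | C1/C=C(/C)[C@@H](O)C/C=C(/C)C1 | intermediate
5 | TBS ether of 4 | C1/C=C(/C)[C@@H](O[Si](C)(C)C(C)(C)C)C/C=C(/C)C1 | intermediate
6 | (1R,2S,4S,5Z)-4-(TBSO)-1,5-dimethylcyclooct-5-ene-1,2-diol | C1/C=C(/C)[C@@H](O[Si](C)(C)C(C)(C)C)C[C@H](O)[C@](C)(O)C1 | intermediate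
7 | C1 monotosylate of 6 | C1/C=C(/C)[C@@H](O[Si](C)(C)C(C)(C)C)C[C@H](OS(=O)(=O)c2ccc(C)cc2)[C@](C)(O)C1 | intermediate
8 | (2Z,4S,6S,7R)-4-(TBSO)-7-hydroxy-3,7-dimethyl-6-(tosyloxy)cyclooct-2-en-1-one | O=C1/C=C(/C)[C@@H](O[Si](C)(C)C(C)(C)C)C[C@H](OS(=O)(=O)c2ccc(C)cc2)[C@](C)(O)C1 | intermediate
9 | bis-TMS siloxydiene from 8 | C[C@@]1(O[Si](C)(C)C)/C=C(/O[Si](C)(C)C)\C=C(\C)[C@@H](O[Si](C)(C)C(C)(C)C)C[C@@H]1OS(=O)(=O)c2ccc(C)cc2 | intermediate
10 | cis-fused dichlorocyclobutanone (drawn diastereomer; the other cis-fused one is equally usable) | C[C@@]1(O[Si](C)(C)C)[C@H]2C(=O)C(Cl)(Cl)[C@@]2(O[Si](C)(C)C)/C=C(/C)[C@@H](O[Si](C)(C)C(C)(C)C)C[C@@H]1OS(=O)(=O)c3ccc(C)cc3 | intermediate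
11 | dechlorinated siloxybicyclo[6.2.0]decenone | C[C@@]1(O[Si](C)(C)C)[C@H]2C(=O)C[C@@]2(O[Si](C)(C)C)/C=C(/C)[C@@H](O[Si](C)(C)C(C)(C)C)C[C@@H]1OS(=O)(=O)c3ccc(C)cc3 | intermediate
12 | cyclobutanolate (drawn protonated) | C[C@@]1(O)[C@H]2C(=O)C[C@@]2(O)/C=C(/C)[C@@H](O[Si](C)(C)C(C)(C)C)C[C@@H]1OS(=O)(=O)c3ccc(C)cc3 | intermediate
13 | ten-membered (4Z)-cyclodec-4-ene-1,3-dione, formed as its Bu4N enolate (drawn protonated) | O=C1/C=C(/C)[C@@H](O[Si](C)(C)C(C)(C)C)C[C@H](OS(=O)(=O)c2ccc(C)cc2)[C@](C)(O)CC(=O)C1 | intermediate
14 | C7-(methoxycarbonylmethyl) dione (C7 labile) | O=C1/C=C(/C)[C@@H](O[Si](C)(C)C(C)(C)C)C[C@H](OS(=O)(=O)c2ccc(C)cc2)[C@](C)(O)CC(=O)C1CC(=O)OC | intermediate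
15 | (7R,8R)-C8-hydroxy enone | O=C1/C=C(/C)[C@@H](O[Si](C)(C)C(C)(C)C)C[C@H](OS(=O)(=O)c2ccc(C)cc2)[C@](C)(O)C[C@@H](O)[C@H]1CC(=O)OC | intermediate
16 | (6R,7R,8R)-6,8-anti-diol methyl ester | O[C@@H]1/C=C(/C)[C@@H](O[Si](C)(C)C(C)(C)C)C[C@H](OS(=O)(=O)c2ccc(C)cc2)[C@](C)(O)C[C@@H](O)[C@H]1CC(=O)OC | intermediate
17 | trans-fused 6,12-olide with free C8–OH and C10–OH, C1–OTs, C3–OTBS | C1C(=O)O[C@@H]2/C=C(/C)[C@@H](O[Si](C)(C)C(C)(C)C)C[C@H](OS(=O)(=O)c3ccc(C)cc3)[C@](C)(O)C[C@@H](O)[C@@H]12 | intermediate
18 | methyl angelate | C/C=C(/C)C(=O)OC | starting material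
19 | (Z)-2-methylbut-2-en-1-ol | C/C=C(/C)CO | intermediate
20 | [(2R,3S)-2,3-dimethyloxiran-2-yl]methanol | OC[C@@]1(C)O[C@H]1C | intermediate
21 | (2S,3S)-2,3-dimethyloxirane-2-carboxylic acid | OC(=O)[C@@]1(C)O[C@H]1C | intermediate
22 | mixed anhydride of 21 with 2,4,6-trichlorobenzoic acid | O=C(OC(=O)[C@@]1(C)O[C@H]1C)c1c(Cl)cc(Cl)cc1Cl | intermediate
23 | C8 epoxyangelate of 17 | C1C(=O)O[C@@H]2/C=C(/C)[C@@H](O[Si](C)(C)C(C)(C)C)C[C@H](OS(=O)(=O)c3ccc(C)cc3)[C@](C)(O)C[C@@H](OC(=O)[C@@]3(C)O[C@H]3C)[C@@H]12 | intermediate
24 | (1R,10R)-epoxy lactone | C1C(=O)O[C@@H]2/C=C(/C)[C@@H](O[Si](C)(C)C(C)(C)C)C[C@H]3O[C@]3(C)C[C@@H](OC(=O)[C@@]3(C)O[C@H]3C)[C@@H]12 | intermediate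
25 | α-(dimethylaminomethyl) lactone (C11 undefined) | CN(C)CC1C(=O)O[C@@H]2/C=C(/C)[C@@H](O[Si](C)(C)C(C)(C)C)C[C@H]3O[C@]3(C)C[C@@H](OC(=O)[C@@]3(C)O[C@H]3C)[C@@H]12 | intermediate
26 | methiodide of 25 | C[N+](C)(C)CC1C(=O)O[C@@H]2/C=C(/C)[C@@H](O[Si](C)(C)C(C)(C)C)C[C@H]3O[C@]3(C)C[C@@H](OC(=O)[C@@]3(C)O[C@H]3C)[C@@H]12.[I-] | intermediate
27 | α-methylene lactone, C3–OTBS | C=C1C(=O)O[C@@H]2/C=C(/C)[C@@H](O[Si](C)(C)C(C)(C)C)C[C@H]3O[C@]3(C)C[C@@H](OC(=O)[C@@]3(C)O[C@H]3C)[C@@H]12 | intermediate
28 | 3-hydroxy compound | C=C1C(=O)O[C@@H]2/C=C(/C)[C@@H](O)C[C@H]3O[C@]3(C)C[C@@H](OC(=O)[C@@]3(C)O[C@H]3C)[C@@H]12 | intermediate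
29 | CNP0167461.1 (1R,3S,6R,7R,8R,10R,2′S,3′S; 4Z) | C=C1C(=O)O[C@@H]2/C=C(/C)[C@@H](OC(=O)CC(C)C)C[C@H]3O[C@]3(C)C[C@@H](OC(=O)[C@@]3(C)O[C@H]3C)[C@@H]12 | target

**Step count**
- Total: 19 steps.
- Longest linear sequence: 16 steps (steps 1–11 and 15–19).

**The three steps most likely to fail**

Step 10.
- What may go wrong: cleavage of the non-fusion bond C6–C7, O-alkylation or double alkylation of the diketonate, and, under basic fluoride, premature displacement of the tosylate or retro-aldol opening at C9–C10.
- Fallback (from 11, rejoining at 14): the two events are separated and no enolate alkylation is used.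
  - Aqueous AcOH/THF at 40 °C removes the TMS groups and runs the ring expansion under protic, fully reversible conditions, and the neutral dione 13 is isolated.
  - The side chain is then introduced by an organocatalytic three-component reductive alkylation (methyl glyoxylate, Hantzsch ester, L-proline, CH2Cl2, rt).
  - The Knoevenagel alkylidene dione F1 forms in the flask and is reduced at once by conjugate hydride transfer to give 14. Only C-substitution is possible and no base is present.

Step 11.
- What may go wrong: incomplete funnelling of C7 if epimerisation is slower than hydride transfer, erosion of 1,3-anti control from a tertiary carbinol inside the ring, and lactonisation onto O8 instead of O6.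
- Fallback (from 14 and 20, rejoining at 23, so that steps 14 and 15 are no longer needed): the relay is interrupted and the two oxygens are differentiated by a Tishchenko hydride transfer.
  - With 1.5 equiv Me4NBH(OAc)3 at −40 °C the hydroxy enone 15 is isolated. Its C7 epimers interconvert through the C6 ketone, so the unwanted epimer can be re-equilibrated.
  - Epoxy alcohol 20 is oxidised (DMP) to (2S,3S)-2,3-dimethyloxirane-2-carbaldehyde F2.
  - An Evans–Tishchenko reaction of 15 with F2 (SmI2, 30 mol %, pre-aged with the aldehyde, THF, −10 °C) transfers the hemiacetal hydride from O8 to C6 (1,3-anti). This leaves the epoxyangelate on O8 and a free C6–OH in the hydroxy ester F3.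
  - In F3 only one lactone can form (PPTS, CH2Cl2), and this gives 23.

Step 4.
- What may go wrong: poor or reversed facial selectivity on the flexible cyclooctadiene, and over-oxidation of the second alkene.
- Fallback (from 3, rejoining at 6): substrate shielding is replaced by two directed reactions.
  - (S)-Me-CBS/catecholborane gives the (1R)-dienol F4.
  - Hydrogen-bond-directed dihydroxylation with OsO4·TMEDA (CH2Cl2, −78 °C, then sulfite work-up) places both new oxygens on the face of the C3–OH to give the all-cis triol F5.
  - MnO2 oxidises only the allylic alcohol to give the keto diol F6.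
  - Saksena–Evans reduction directed by the C1–OH returns C3 with the required 1,3-anti relationship to give the triol F7.
  - Selective silylation of the allylic C3–OH (TBSCl, imidazole, −20 °C), favoured because C1–OH is neopentylic, gives 6.

**Further compounds**
F1 | step 10 | Knoevenagel alkylidene dione (C7=C11) | O=C1/C=C(/C)[C@@H](O[Si](C)(C)C(C)(C)C)C[C@H](OS(=O)(=O)c2ccc(C)cc2)[C@](C)(O)CC(=O)C1=CC(=O)OC
F2 | step 11 | (2S,3S)-2,3-dimethyloxirane-2-carbaldehyde | O=C[C@@]1(C)O[C@H]1C
F3 | step 11 | C6-hydroxy C8-epoxyangelate methyl ester | O[C@@H]1/C=C(/C)[C@@H](O[Si](C)(C)C(C)(C)C)C[C@H](OS(=O)(=O)c2ccc(C)cc2)[C@](C)(O)C[C@@H](OC(=O)[C@@]2(C)O[C@H]2C)[C@H]1CC(=O)OC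
F4 | step 4 | (1R,2Z,6Z)-2,6-dimethylcycloocta-2,6-dien-1-ol | C1/C=C(/C)[C@H](O)C/C=C(/C)C1
F5 | step 4 | all-cis triol (C3 R; C1 S; C10 R) | C1/C=C(/C)[C@H](O)C[C@H](O)[C@](C)(O)C1
F6 | step 4 | keto diol (C3 ketone; C1 S; C10 R) | C1/C=C(/C)C(=O)C[C@H](O)[C@](C)(O)C1
F7 | step 4 | triol with C3 S (1,3-anti to C1–OH) | C1/C=C(/C)[C@@H](O)C[C@H](O)[C@](C)(O)C1
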